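(The numbers in the tables were generated by integration with made-up constants; scatter was added.)

**Late stall.** Late in the dawn run Q still read 29% at 20.0 min, though that flask held more J than Q. Q is the substrate, J the reagent, E the mono adduct, Z the bis adduct, G the by-product, D a product formed on the way, and L a species formed from J and G. The spring run is the opening of the flask asked about.

| setting | spring | dawn | flask |
|---|---|---|---|
| Q | 0.20 M | 0.20 M | 0.20 M |
| J | 0.16 M | 0.24 M | 0.160 M |
| remark | the very flask that is asked about, followed so far | run made earlier |  |
| time |  |  | 20 min |

- spring (time / min: Q / %, E / %): 0.833: 79, 22; 1.50: 73, 28; 2.50: 65, 33; 3.00: 64, 34; 4.00: 61, 36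
- dawn (time / min: Q / %, E / %): 4.00: 46, 52; 8.00: 36, 63; 12.0: 34, 65; 15.0: 27, 66; 20.0: 29, 68

(standard deviation of a reading: 2 percentage points)

- what is said of G includes L
- candidate steps: J + E -> Z + G; J + G <-> L; Q + J -> E + G; G -> D
- the earlier runs do not show how much of J is bound; that part of a forecast is a guess

- part of the Q that has reacted at 20 min
- share of the unused J that is free and not bound as L, at 20 min

**Bench count.** The bench rule is one J per Q. It makes J the limiting reagent in the spring flask and lets 80.0% of Q react, yet the spring readings show 39.0% reacted at 4.00 min, and slowing.

**One molecule.** So I followed one J. Meeting Q, it makes E and one G, and that G may bind a second J as L. If it always does, each Q reacted costs two J, and free J ends at the parking mark, half the J charge over the Q charge: 40.0% for the spring flask. The bench count stops working where J over Q falls below 2, and spring and dawn stand at 0.800 and 1.20.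

**My reckoning.** The dawn mark is 60.0%, and dawn read 71.0% reacted at 20.0 min, so by that reading each Q reacted in the dawn run cost at most 1.69 J on average, not 2. Adding that excess to the spring mark, I expected 51.0% at 20 min. For the free share I have no figure, since the runs do not show how much J is bound.

**The forecast.** It gave 52% reacted and 7% of the unused J free, holding that “Free J then collapses to a few mM and the rate falls sharply”. Its figure came by stepping the flask by hand, not by my addition.

**The result.** The flask gave 56.2% reacted and 11.6% free.

    J + E → Z + G (k = 0.200 M⁻¹ min⁻¹)
    J + G ⇌ L, settled at all times (K = 130 M⁻¹)
    Q + J → E + G (k = 2.30 M⁻¹ min⁻¹)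
    G → D (k = 0.0250 min⁻¹)

The flask passed its mark by 16 percentage points. Its answer moved 5 points with J charged at 0.141 M or 0.181 M. In the neighbouring flask Q was cut to 0.050 M, which is 3.20 equiv of J. Its mark is 160%, more than the whole Q charge, so the reckoning shows no stall there. That flask reached 97.0% reacted at 20 min, with 77.5% of its Q as E and 19.5% as Z.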